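**Plan**
1. The last cuts are protecting groups: the methyl ether on the C3 oxygen of ring B and a dioxolane on the ring A ketone.
2. Key cut, ring B (C1 = the carbon bearing the CH2 group): the C4–acyl bond and the neighbouring C5–O bond are broken together. Acyl on C4, hydroxyl on C5 and the second oxygen on C3 is the pattern a 3-methoxyaryne (triple bond C4–C5) gives when it takes up 4-methylpentanoic acid.
3. The aryne precursor (C4–SiMe3, C5–OTf) is traced to a C5 O-carbamate, which directs lithiation and silylation to C4 and is then exchanged for triflate.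
4. The CH2–C1 bond is cut to 3-bromo-5-methoxyphenol (as its carbamate) and 4'-methoxyacetophenone, joined by palladium-catalysed enolate arylation.
5. Forward order: carbamate, C–C coupling, ketal, C–Si, O–Tf, aryne insertion (two bonds, no ring closed), ketal removal, O-demethylation. The target has no stereocentre, so no stereocontrol is needed.

Key step: step 7

Remark: compounds 1, 3 and 10 are taken as purchased, and ring B is numbered from the CH2-bearing carbon (C1) throughout.

**Step 1**
Reactants: 1 3-bromo-5-methoxyphenol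
Product: 2 3-bromo-5-methoxyphenyl N,N-diethylcarbamate
Conditions: Et2NCOCl, K2CO3, MeCN, reflux
Reagents that add atoms: N,N-diethylcarbamoyl chloride, CCN(CC)C(Cl)=O
Why: O-carbamoylation of the phenoxide should give a carbamate that withstands the phosphate base of step 2 and the acid of step 3 and later serves as the ortho-directing group.

**Step 2**
Reactants: 2 3-bromo-5-methoxyphenyl N,N-diethylcarbamate; 3 1-(4-methoxyphenyl)ethan-1-one (4'-methoxyacetophenone)
Product: 4 3-methoxy-5-[2-(4-methoxyphenyl)-2-oxoethyl]phenyl N,N-diethylcarbamate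
Conditions: Pd2(dba)3 (cat.), Xantphos (cat.), K3PO4, toluene, 90 °C (3 in slight excess)
Reagents that add atoms: none
Why: Buchwald–Hartwig-type α-arylation of a methyl ketone (oxidative addition of zerovalent palladium into the C–Br bond, exchange with the potassium enolate of 3, reductive elimination); the wide-bite-angle ligand and the mild base should favour monoarylation and spare the carbamate.

**Step 3**
Reactants: 4 3-methoxy-5-[2-(4-methoxyphenyl)-2-oxoethyl]phenyl N,N-diethylcarbamate
Product: 5 3-methoxy-5-{[2-(4-methoxyphenyl)-1,3-dioxolan-2-yl]methyl}phenyl N,N-diethylcarbamate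
Conditions: HOCH2CH2OH, p-TsOH·H2O (cat.), toluene, reflux, Dean–Stark
Reagents that add atoms: ethane-1,2-diol (ethylene glycol), OCCO
Why: acid-catalysed ketalisation driven by azeotropic removal of water masks the enolisable ketone before organolithium and aryne chemistry, while carbamate and aryl ethers are inert.

**Step 4**
Reactants: 5 3-methoxy-5-{[2-(4-methoxyphenyl)-1,3-dioxolan-2-yl]methyl}phenyl N,N-diethylcarbamate
Product: 7 3-methoxy-5-{[2-(4-methoxyphenyl)-1,3-dioxolan-2-yl]methyl}-2-(trimethylsilyl)phenyl N,N-diethylcarbamate, via ring B C4 aryllithium 6 (not isolated)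
Conditions: s-BuLi, TMEDA, THF, −78 °C; then TMSCl, −78 °C to rt; sat. aq. NaHCO3 work-up
Reagents that add atoms: chlorotrimethylsilane, C[Si](C)(C)Cl
Why: directed ortho-metalation removes the C4 hydrogen, the only one flanked by both the carbamate and the methoxy group, and silylation at −78 °C should outrun the anionic Fries shift of the carbamoyl group; the ketal is inert to base.

**Step 5**
Reactants: 7 3-methoxy-5-{[2-(4-methoxyphenyl)-1,3-dioxolan-2-yl]methyl}-2-(trimethylsilyl)phenyl N,N-diethylcarbamate
Product: 8 3-methoxy-5-{[2-(4-methoxyphenyl)-1,3-dioxolan-2-yl]methyl}-2-(trimethylsilyl)phenol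
Conditions: LiAlH4, THF, 0 °C to reflux; aq. potassium sodium tartrate work-up
Reagents that add atoms: none
Why: hydride reduction of the aryl carbamate releases the phenoxide and takes the carbamoyl carbon to an N-methyl group; the ketal, the aryl–silicon bond and the methyl ethers do not react with LiAlH4, and the non-acidic work-up avoids protodesilylation.

**Step 6**
Reactants: 8 3-methoxy-5-{[2-(4-methoxyphenyl)-1,3-dioxolan-2-yl]methyl}-2-(trimethylsilyl)phenol
Product: 9 3-methoxy-5-{[2-(4-methoxyphenyl)-1,3-dioxolan-2-yl]methyl}-2-(trimethylsilyl)phenyl trifluoromethanesulfonate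
Conditions: PhNTf2, DBU, MeCN, 40 °C
Reagents that add atoms: N-phenylbis(trifluoromethanesulfonimide), O=S(=O)(N(c1ccccc1)S(=O)(=O)C(F)(F)F)C(F)(F)F
Why: O-sulfonylation of the hindered phenoxide with a mild triflyl donor under non-acidic conditions is the standard way to complete an ortho-silylaryl triflate and leaves the ketal intact.

**Step 7**
Reactants: 9 3-methoxy-5-{[2-(4-methoxyphenyl)-1,3-dioxolan-2-yl]methyl}-2-(trimethylsilyl)phenyl trifluoromethanesulfonate; 10 4-methylpentanoic acid
Product: 13 1-(2-hydroxy-6-methoxy-4-{[2-(4-methoxyphenyl)-1,3-dioxolan-2-yl]methyl}phenyl)-4-methylpentan-1-one, via cesium 4-methylpentanoate 11 (not isolated), via ring B C4–C5 aryne 12 (not isolated)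
Conditions: 10 (1.0 equiv), CsF (4 equiv), THF, 125 °C, sealed tube
Reagents that add atoms: none
Why: Fluoride attacks silicon at C4 and the resulting carbanion expels triflate from C5, giving aryne 12 with the triple bond between C4 and C5 of ring B. Carboxylate 11 adds through oxygen to C5, the aryne carbon remote from the C3 methoxy group, because the negative charge building up on C4 is then stabilised inductively by the adjacent C–O bond. The C4 anion attacks the neighbouring ester carbonyl through a four-membered transition state and the acyl group moves from oxygen to carbon (an anionic Fries-type 1,3-shift), so the C5–O and C4–acyl bonds are formed in one operation and the C5 phenoxide remains. The closest known reaction is the fluoride-induced insertion of arynes into the C–O bond of carboxylic acids, which gives ortho-hydroxyaryl ketones; no ring is closed and no stereocentre is created. The step needs regioselectivity, which the C3 methoxy group secures, and acyl transfer faster than protonation of the aryl anion, which the hot aprotic medium and the use of only one equivalent of acid, held as its cesium salt, are meant to secure. The dioxolane keeps the enolisable ring A ketone and its acidic methylene away from the aryne and from fluoride.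

**Step 8**
Reactants: 13 1-(2-hydroxy-6-methoxy-4-{[2-(4-methoxyphenyl)-1,3-dioxolan-2-yl]methyl}phenyl)-4-methylpentan-1-one
Product: 14 1-{2-hydroxy-6-methoxy-4-[2-(4-methoxyphenyl)-2-oxoethyl]phenyl}-4-methylpentan-1-one
Conditions: 1 M aq. HCl, THF, rt
Reagents that add atoms: water, O
Why: acid-catalysed ketal hydrolysis through the oxocarbenium ion stabilised by the 4-methoxyphenyl group should be fast, and the hydrogen-bonded hydroxy ketone and the aryl methyl ethers are stable to dilute acid.

**Step 9**
Reactants: 14 1-{2-hydroxy-6-methoxy-4-[2-(4-methoxyphenyl)-2-oxoethyl]phenyl}-4-methylpentan-1-one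
Product: 15 1-{2,6-dihydroxy-4-[2-(4-methoxyphenyl)-2-oxoethyl]phenyl}-4-methylpentan-1-one (CNP0142242.0)
Conditions: BCl3 (3 equiv), CH2Cl2, −78 °C to rt; then H2O
Reagents that add atoms: none
Why: chelation-controlled Lewis-acid ether cleavage, in which boron bridges the ring B ketone oxygen and the adjacent C3 methoxy oxygen and chloride removes the methyl group; the ring A ether has no neighbouring donor and its oxygen is deactivated by the para carbonyl, so it should remain.

**Compound list**
1 | 3-bromo-5-methoxyphenol | COc1cc(O)cc(Br)c1 | starting material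
2 | 3-bromo-5-methoxyphenyl N,N-diethylcarbamate | CCN(CC)C(=O)Oc1cc(Br)cc(OC)c1 | intermediate
3 | 1-(4-methoxyphenyl)ethan-1-one (4'-methoxyacetophenone) | COc1ccc(C(C)=O)cc1 | starting material
4 | 3-methoxy-5-[2-(4-methoxyphenyl)-2-oxoethyl]phenyl N,N-diethylcarbamate | CCN(CC)C(=O)Oc1cc(CC(=O)c2ccc(OC)cc2)cc(OC)c1 | intermediate
5 | 3-methoxy-5-{[2-(4-methoxyphenyl)-1,3-dioxolan-2-yl]methyl}phenyl N,N-diethylcarbamate | CCN(CC)C(=O)Oc1cc(CC2(c3ccc(OC)cc3)OCCO2)cc(OC)c1 | intermediate
6 | {2-[(diethylcarbamoyl)oxy]-6-methoxy-4-{[2-(4-methoxyphenyl)-1,3-dioxolan-2-yl]methyl}phenyl}lithium (5 lithiated at C4 of ring B) | CCN(CC)C(=O)Oc1cc(CC2(c3ccc(OC)cc3)OCCO2)cc(OC)c1[Li] | intermediate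
7 | 3-methoxy-5-{[2-(4-methoxyphenyl)-1,3-dioxolan-2-yl]methyl}-2-(trimethylsilyl)phenyl N,N-diethylcarbamate | CCN(CC)C(=O)Oc1cc(CC2(c3ccc(OC)cc3)OCCO2)cc(OC)c1[Si](C)(C)C | intermediate
8 | 3-methoxy-5-{[2-(4-methoxyphenyl)-1,3-dioxolan-2-yl]methyl}-2-(trimethylsilyl)phenol | COc1cc(CC2(c3ccc(OC)cc3)OCCO2)cc(O)c1[Si](C)(C)C | intermediate
9 | 3-methoxy-5-{[2-(4-methoxyphenyl)-1,3-dioxolan-2-yl]methyl}-2-(trimethylsilyl)phenyl trifluoromethanesulfonate | COc1ccc(C2(Cc3cc(OC)c([Si](C)(C)C)c(OS(=O)(=O)C(F)(F)F)c3)OCCO2)cc1 | intermediate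
10 | 4-methylpentanoic acid | CC(C)CCC(=O)O | starting material
11 | cesium 4-methylpentanoate | CC(C)CCC(=O)[O-].[Cs+] | intermediate
12 | 3-methoxy-5-{[2-(4-methoxyphenyl)-1,3-dioxolan-2-yl]methyl}benzyne (1,2-didehydrobenzene, triple bond C4–C5 of ring B) | COC1=CC(CC2(OCCO2)c2ccc(OC)cc2)=CC#C1 | intermediate
13 | 1-(2-hydroxy-6-methoxy-4-{[2-(4-methoxyphenyl)-1,3-dioxolan-2-yl]methyl}phenyl)-4-methylpentan-1-one | COc1ccc(C2(Cc3cc(OC)c(C(=O)CCC(C)C)c(O)c3)OCCO2)cc1 | intermediate
14 | 1-{2-hydroxy-6-methoxy-4-[2-(4-methoxyphenyl)-2-oxoethyl]phenyl}-4-methylpentan-1-one | COc1ccc(C(=O)Cc2cc(OC)c(C(=O)CCC(C)C)c(O)c2)cc1 | intermediate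
15 | 1-{2,6-dihydroxy-4-[2-(4-methoxyphenyl)-2-oxoethyl]phenyl}-4-methylpentan-1-one (CNP0142242.0) | COc1ccc(C(=O)Cc2cc(O)c(C(=O)CCC(C)C)c(O)c2)cc1 | target

**Step count**
Total: 9 steps. Longest linear sequence: 9 steps (1 to 15).

**Steps most likely to fail**

Step 7. The C4 aryl anion may be protonated before the acyl group shifts, which would stop at O-arylation of the acid, and the product phenoxide may be arylated by a second aryne. The fallback keeps the aryne but gives it a carbonyl partner that cannot be lost by protonation; it sets out from 9 and returns at 13. Compound 9 is treated with CsF in DMF at rt, so that aryne 12 inserts into the C=O bond of the formamide (oxygen to C5, carbon to C4). Aqueous work-up should give 2-hydroxy-6-methoxy-4-{[2-(4-methoxyphenyl)-1,3-dioxolan-2-yl]methyl}benzaldehyde F1. Addition of 3-methylbutylmagnesium bromide (2.2 equiv, THF, 0 °C) should give racemic 2-(1-hydroxy-4-methylpentyl)-3-methoxy-5-{[2-(4-methoxyphenyl)-1,3-dioxolan-2-yl]methyl}phenol F2. Oxidation of the benzylic alcohol with MnO2 in CH2Cl2 leads to 13.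

Step 9. Once BCl3 has reacted with the C5 phenol, the aryloxyboron chelate may occupy the ketone oxygen, so that cleavage of the C3 methyl ether becomes slow and longer exposure starts to remove the ring A methyl group. The fallback frees the carbonyl for chelation by capping the phenol first; it sets out from 14 and returns at 15. Acetylation (Ac2O, pyridine, DMAP, CH2Cl2) should give 3-methoxy-5-[2-(4-methoxyphenyl)-2-oxoethyl]-2-(4-methylpentanoyl)phenyl acetate F3. BCl3 (CH2Cl2, −78 to 0 °C) then meets an ordinary ortho-methoxyaryl ketone and should give 3-hydroxy-5-[2-(4-methoxyphenyl)-2-oxoethyl]-2-(4-methylpentanoyl)phenyl acetate F4. Methanolysis of the acetate (K2CO3, MeOH, rt) gives 15.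

Step 2. A second arylation at the more acidic methylene of the product, or slow coupling of the electron-rich bromide, may erode the monoarylation. The fallback builds the same carbon–carbon bond through an alkyne; it sets out from 2 and returns at 4. Sonogashira coupling of 2 with 1-ethynyl-4-methoxybenzene (Pd(PPh3)2Cl2, CuI, Et3N, 60 °C) should give 3-methoxy-5-[(4-methoxyphenyl)ethynyl]phenyl N,N-diethylcarbamate F5. Acid-catalysed hydration (p-TsOH·H2O, EtOH/H2O, reflux) places the oxygen on the alkyne carbon attached to the 4-methoxyphenyl ring, which best stabilises the vinyl cation, and gives 4.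

**Further compounds**
F1 | step 7 | 2-hydroxy-6-methoxy-4-{[2-(4-methoxyphenyl)-1,3-dioxolan-2-yl]methyl}benzaldehyde | COc1ccc(C2(Cc3cc(OC)c(C=O)c(O)c3)OCCO2)cc1
F2 | step 7 | 2-(1-hydroxy-4-methylpentyl)-3-methoxy-5-{[2-(4-methoxyphenyl)-1,3-dioxolan-2-yl]methyl}phenol (racemic) | COc1ccc(C2(Cc3cc(OC)c(C(O)CCC(C)C)c(O)c3)OCCO2)cc1
F3 | step 9 | 3-methoxy-5-[2-(4-methoxyphenyl)-2-oxoethyl]-2-(4-methylpentanoyl)phenyl acetate | COc1ccc(C(=O)Cc2cc(OC)c(C(=O)CCC(C)C)c(OC(C)=O)c2)cc1
F4 | step 9 | 3-hydroxy-5-[2-(4-methoxyphenyl)-2-oxoethyl]-2-(4-methylpentanoyl)phenyl acetate | COc1ccc(C(=O)Cc2cc(O)c(C(=O)CCC(C)C)c(OC(C)=O)c2)cc1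
F5 | step 2 | 3-methoxy-5-[(4-methoxyphenyl)ethynyl]phenyl N,N-diethylcarbamate | CCN(CC)C(=O)Oc1cc(C#Cc2ccc(OC)cc2)cc(OC)c1
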